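**Plan**

- Retrosynthetic cuts, in order: the helper C4–OH of unit 2 and the benzyl ethers; then C2–C3 and O1–C8a of the unit 2 pyran ring (to a 2-fluorophenyl benzyl ketone plus ethyl formate); then the C4(unit 1)–C5'(unit 2) bond (to a C4 cation and an arene). Both halves converge on one deoxybenzoin, 5.
- Forward: 5 (Pd α-arylation) is annulated and reduced to cis-isoflavan-4-ol 9, which closes ring C of unit 1. A second molecule of 5 captures the C4 cation of 9. Ring C of unit 2 is then closed on the coupled ketone 11 and reduced.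
- Enabling feature: C4 of unit 2 lies between C3 and ring-A carbon C4a. As a carbonyl it makes C3–H acidic and turns the ortho C8a–F into a vinylogous acyl fluoride, so HCO2Et enters as the C2–O1 unit between C3 and C8a. The same carbonyl keeps ring A of 5 out of the Friedel–Crafts step.
- Stereochemistry: C3 of each unit comes from Ru-catalysed asymmetric transfer hydrogenation with dynamic kinetic resolution (catalyst control). C4 of unit 1 comes from attack of the arene anti to the C3 aryl group (substrate control, trans).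

Key step: step 7

Remark: flavonoid numbering is used for both halves (unit 1 = the 4-aryl isoflavan; unit 2 = the isoflavan bonded through C5' of its B ring). The (R,R) ruthenium complex is assumed to give the (4R) carbinol, as it does with simple aryl alkyl ketones; its mirror image would be used if the sense were the opposite.

**Route**

Step 1
Reactants: 1 2-bromo-5-methoxyphenol
Product: 2 2-(benzyloxy)-1-bromo-4-methoxybenzene
Conditions: BnBr, K2CO3, DMF, rt
Reagents that add atoms: benzyl bromide, BrCc1ccccc1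
Why: Williamson ether synthesis (SN2 of the phenoxide on benzyl bromide); the benzyl ether should survive every later base- and acid-mediated step and is removed in the last step.

Step 2
Reactants: 3 1-(2-fluoro-4-hydroxyphenyl)ethan-1-one
Product: 4 1-[4-(benzyloxy)-2-fluorophenyl]ethan-1-one
Conditions: BnBr, K2CO3, acetone, reflux
Reagents that add atoms: benzyl bromide, BrCc1ccccc1
Why: Williamson ether synthesis; the weak base should leave the methyl ketone and the aryl fluoride untouched.

Step 3
Reactants: 4 1-[4-(benzyloxy)-2-fluorophenyl]ethan-1-one (1.3 equiv); 2 2-(benzyloxy)-1-bromo-4-methoxybenzene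
Product: 5 1-[4-(benzyloxy)-2-fluorophenyl]-2-[2-(benzyloxy)-4-methoxyphenyl]ethan-1-one
Conditions: Pd(OAc)2 (2 mol %), XPhos (4 mol %), K3PO4, toluene, 90 °C
Reagents that add atoms: none
Why: Palladium-catalysed ketone α-arylation (Buchwald–Hartwig type): the potassium enolate of 4 couples with the arylpalladium bromide from 2, the bulky biarylphosphine and the ortho-benzyloxy group should favour mono-arylation, and the C–F bond is inert to the catalyst.

Step 4
Reactants: 5 1-[4-(benzyloxy)-2-fluorophenyl]-2-[2-(benzyloxy)-4-methoxyphenyl]ethan-1-one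
Product: 7 7-(benzyloxy)-3-[2-(benzyloxy)-4-methoxyphenyl]-4H-chromen-4-one, via sodium formyl enolate 6 (not isolated)
Conditions: NaH (3 equiv), HCO2Et (10 equiv), THF, 0 °C to rt; then DMF, 90 °C
Reagents that add atoms: ethyl formate, CCOC=O
Why: Claisen formylation of the doubly activated CH2 followed by intramolecular addition–elimination of the enolate oxygen at the fluorine-bearing carbon ortho to the ketone (chromone closure by O-arylation), the same domino as step 7 on the simple ketone; no stereocentre is formed.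

Step 5
Reactants: 7 7-(benzyloxy)-3-[2-(benzyloxy)-4-methoxyphenyl]-4H-chromen-4-one
Product: 9 (3R,4R)-7-(benzyloxy)-3-[2-(benzyloxy)-4-methoxyphenyl]chroman-4-ol, via isoflavanone 8 (not isolated)
Conditions: RuCl[(R,R)-TsDPEN](p-cymene) (5 mol %), HCO2H/Et3N (5:2), EtOAc, 45 °C
Reagents that add atoms: none
Why: Noyori–Ikariya asymmetric transfer hydrogenation run as a cascade: the ruthenium hydride first reduces the chromone C2=C3 bond to isoflavanone 8, whose C3 epimerises rapidly through the enol, and the (R,R) catalyst then reduces one ketone enantiomer faster (dynamic kinetic resolution) with hydride delivered anti to the 3-aryl group, which should give the cis-(3R,4R) alcohol with both centres under catalyst control.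

Step 6
Reactants: 9 (3R,4R)-7-(benzyloxy)-3-[2-(benzyloxy)-4-methoxyphenyl]chroman-4-ol; 5 1-[4-(benzyloxy)-2-fluorophenyl]-2-[2-(benzyloxy)-4-methoxyphenyl]ethan-1-one (1.5 equiv)
Product: 11 1-[4-(benzyloxy)-2-fluorophenyl]-2-{2-(benzyloxy)-5-[(3R,4S)-7-(benzyloxy)-3-[2-(benzyloxy)-4-methoxyphenyl]chroman-4-yl]-4-methoxyphenyl}ethan-1-one, via benzylic cation 10 (not isolated)
Conditions: BF3·OEt2 (20 mol %), 4 Å MS, CH2Cl2, −78 to −20 °C
Reagents that add atoms: none
Why: Friedel–Crafts alkylation by an SN1 path: ionisation gives cation 10, stabilised by the para benzyloxy group and the ortho ring oxygen of ring A, which should be captured by C5' of the resorcinol-diether ring of 5 (para to OBn, ortho to OMe; the other ring of 5 is deactivated by its ketone) from the face anti to the C3 aryl group, giving the 3,4-trans (3R,4S) product as in the 4-arylation of flavan-4-ol derivatives in proanthocyanidin synthesis.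

Step 7
Reactants: 11 1-[4-(benzyloxy)-2-fluorophenyl]-2-{2-(benzyloxy)-5-[(3R,4S)-7-(benzyloxy)-3-[2-(benzyloxy)-4-methoxyphenyl]chroman-4-yl]-4-methoxyphenyl}ethan-1-one
Product: 13 7-(benzyloxy)-3-{2-(benzyloxy)-5-[(3R,4S)-7-(benzyloxy)-3-[2-(benzyloxy)-4-methoxyphenyl]chroman-4-yl]-4-methoxyphenyl}-4H-chromen-4-one, via sodium formyl enolate 12 (not isolated)
Conditions: NaH (3 equiv), HCO2Et (10 equiv), THF, 0 °C to rt; then DMF, 90 °C
Reagents that add atoms: ethyl formate, CCOC=O
Why: Sodium hydride deprotonates C3 of unit 2, the only carbon acid in 11 (flanked by the C4 ketone and ring B), and the enolate undergoes Claisen condensation with ethyl formate to form the C2–C3 bond, the product being held as the chelated sodium enolate 12; on heating in DMF the formyl-derived enolate oxygen adds to C8a, ortho to the ketone, and fluoride leaves through a Meisenheimer complex, forming the O1–C8a bond. The closest known reaction types are the formylation of deoxybenzoins in isoflavone synthesis and the base-mediated intramolecular O-arylation of 1-(2-halophenyl)-1,3-dicarbonyl compounds to chromones, the oxygen counterpart of the Grohe–Heitzer quinolone closure. The pyranone ring closes as a six-membered, formally 6-endo-trig conjugate addition to the vinylogous acyl fluoride O=C4–C4a=C8a–F followed by loss of fluoride, driven by formation of the aromatic benzopyranone. No stereocentre is created, because C3 becomes trigonal and is set in step 8; the two centres of unit 1 lie away from any acidifying group and should not epimerise. The step needs C- over O-formylation, a single formylation and O- over C-arylation: O-formates revert under the alkoxide, the formyl ketone is withdrawn from further reaction as its enolate, and only the enolate oxygen can reach C8a through a six-membered transition state. The C4 ketone that secures all of this is the helper group and is removed in steps 8 and 9.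

Step 8
Reactants: 13 7-(benzyloxy)-3-{2-(benzyloxy)-5-[(3R,4S)-7-(benzyloxy)-3-[2-(benzyloxy)-4-methoxyphenyl]chroman-4-yl]-4-methoxyphenyl}-4H-chromen-4-one
Product: 15 (3R,4R)-7-(benzyloxy)-3-{2-(benzyloxy)-5-[(3R,4S)-7-(benzyloxy)-3-[2-(benzyloxy)-4-methoxyphenyl]chroman-4-yl]-4-methoxyphenyl}chroman-4-ol, via isoflavanone 14 (not isolated)
Conditions: RuCl[(R,R)-TsDPEN](p-cymene) (5 mol %), HCO2H/Et3N (5:2), EtOAc, 45 °C
Reagents that add atoms: none
Why: The same Noyori–Ikariya conjugate reduction/dynamic kinetic resolution cascade as step 5; the centres of unit 1 are remote and not enolisable, so the (R,R) catalyst alone should set C3 and C4 of unit 2 as cis-(3R,4R).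

Step 9
Reactants: 15 (3R,4R)-7-(benzyloxy)-3-{2-(benzyloxy)-5-[(3R,4S)-7-(benzyloxy)-3-[2-(benzyloxy)-4-methoxyphenyl]chroman-4-yl]-4-methoxyphenyl}chroman-4-ol
Product: 17 (3R)-3-{2-hydroxy-5-[(3R,4S)-7-hydroxy-3-(2-hydroxy-4-methoxyphenyl)chroman-4-yl]-4-methoxyphenyl}chroman-7-ol, via debenzylated alcohol 16 (not isolated)
Conditions: H2 (1 atm), 10% Pd/C, EtOAc/AcOH (4:1), rt
Reagents that add atoms: none
Why: Catalytic hydrogenolysis: the four benzyl ethers should cleave first to give 16, and the electron-rich benzylic C4–OH of unit 2 (para to the freed 7-OH) is then cleaved under the acid-assisted conditions used for isoflavan-4-ols, while C3 of unit 2 and both centres of unit 1 take no part, so all three stereocentres should be retained.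

**Compound list**

1 | 2-bromo-5-methoxyphenol | COc1ccc(Br)c(O)c1 | starting material
2 | 2-(benzyloxy)-1-bromo-4-methoxybenzene | COc1ccc(Br)c(OCc2ccccc2)c1 | intermediate
3 | 1-(2-fluoro-4-hydroxyphenyl)ethan-1-one | CC(=O)c1ccc(O)cc1F | starting material
4 | 1-[4-(benzyloxy)-2-fluorophenyl]ethan-1-one | CC(=O)c1ccc(OCc2ccccc2)cc1F | intermediate
5 | 1-[4-(benzyloxy)-2-fluorophenyl]-2-[2-(benzyloxy)-4-methoxyphenyl]ethan-1-one (deoxybenzoin) | COc1ccc(CC(=O)c2ccc(OCc3ccccc3)cc2F)c(OCc2ccccc2)c1 | intermediate
6 | sodium (Z)-enolate of 3-[4-(benzyloxy)-2-fluorophenyl]-2-[2-(benzyloxy)-4-methoxyphenyl]-3-oxopropanal | COc1ccc(/C(=C/[O-])C(=O)c2ccc(OCc3ccccc3)cc2F)c(OCc2ccccc2)c1.[Na+] | intermediate (not isolated)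
7 | 7-(benzyloxy)-3-[2-(benzyloxy)-4-methoxyphenyl]-4H-chromen-4-one (isoflavone) | COc1ccc(-c2coc3cc(OCc4ccccc4)ccc3c2=O)c(OCc2ccccc2)c1 | intermediate
8 | 7-(benzyloxy)-3-[2-(benzyloxy)-4-methoxyphenyl]chroman-4-one (isoflavanone, C3 epimers interconverting) | COc1ccc(C2COc3cc(OCc4ccccc4)ccc3C2=O)c(OCc2ccccc2)c1 | intermediate (not isolated)
9 | (3R,4R)-7-(benzyloxy)-3-[2-(benzyloxy)-4-methoxyphenyl]chroman-4-ol (cis) | COc1ccc([C@@H]2COc3cc(OCc4ccccc4)ccc3[C@@H]2O)c(OCc2ccccc2)c1 | intermediate
10 | (3R)-7-(benzyloxy)-3-[2-(benzyloxy)-4-methoxyphenyl]chroman-4-ylium (benzylic cation) | COc1ccc([C@@H]2COc3cc(OCc4ccccc4)ccc3[CH+]2)c(OCc2ccccc2)c1 | intermediate (not isolated)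
11 | 1-[4-(benzyloxy)-2-fluorophenyl]-2-{2-(benzyloxy)-5-[(3R,4S)-7-(benzyloxy)-3-[2-(benzyloxy)-4-methoxyphenyl]chroman-4-yl]-4-methoxyphenyl}ethan-1-one | COc1ccc([C@@H]2COc3cc(OCc4ccccc4)ccc3[C@H]2c2cc(CC(=O)c3ccc(OCc4ccccc4)cc3F)c(OCc3ccccc3)cc2OC)c(OCc2ccccc2)c1 | intermediate
12 | sodium (Z)-enolate of the 2-formyl derivative of ketone 11 | COc1ccc([C@@H]2COc3cc(OCc4ccccc4)ccc3[C@H]2c2cc(/C(=C/[O-])C(=O)c3ccc(OCc4ccccc4)cc3F)c(OCc3ccccc3)cc2OC)c(OCc2ccccc2)c1.[Na+] | intermediate (not isolated)
13 | 7-(benzyloxy)-3-{2-(benzyloxy)-5-[(3R,4S)-7-(benzyloxy)-3-[2-(benzyloxy)-4-methoxyphenyl]chroman-4-yl]-4-methoxyphenyl}-4H-chromen-4-one | COc1ccc([C@@H]2COc3cc(OCc4ccccc4)ccc3[C@H]2c2cc(-c3coc4cc(OCc5ccccc5)ccc4c3=O)c(OCc3ccccc3)cc2OC)c(OCc2ccccc2)c1 | intermediate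
14 | 7-(benzyloxy)-3-{2-(benzyloxy)-5-[(3R,4S)-7-(benzyloxy)-3-[2-(benzyloxy)-4-methoxyphenyl]chroman-4-yl]-4-methoxyphenyl}chroman-4-one (C3 of unit 2 epimerising) | COc1ccc([C@@H]2COc3cc(OCc4ccccc4)ccc3[C@H]2c2cc(C3COc4cc(OCc5ccccc5)ccc4C3=O)c(OCc3ccccc3)cc2OC)c(OCc2ccccc2)c1 | intermediate (not isolated)
15 | (3R,4R)-7-(benzyloxy)-3-{2-(benzyloxy)-5-[(3R,4S)-7-(benzyloxy)-3-[2-(benzyloxy)-4-methoxyphenyl]chroman-4-yl]-4-methoxyphenyl}chroman-4-ol | COc1ccc([C@@H]2COc3cc(OCc4ccccc4)ccc3[C@H]2c2cc([C@@H]3COc4cc(OCc5ccccc5)ccc4[C@@H]3O)c(OCc3ccccc3)cc2OC)c(OCc2ccccc2)c1 | intermediate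
16 | (3R,4R)-3-{2-hydroxy-5-[(3R,4S)-7-hydroxy-3-(2-hydroxy-4-methoxyphenyl)chroman-4-yl]-4-methoxyphenyl}chromane-4,7-diol | COc1ccc([C@@H]2COc3cc(O)ccc3[C@H]2c2cc([C@@H]3COc4cc(O)ccc4[C@@H]3O)c(O)cc2OC)c(O)c1 | intermediate (not isolated)
17 | (3R)-3-{2-hydroxy-5-[(3R,4S)-7-hydroxy-3-(2-hydroxy-4-methoxyphenyl)chroman-4-yl]-4-methoxyphenyl}chroman-7-ol | COc1ccc([C@@H]2COc3cc(O)ccc3[C@H]2c2cc([C@@H]3COc4cc(O)ccc4C3)c(O)cc2OC)c(O)c1 | target

**Count and risks**

Total step count: 9. Longest linear sequence: 8 steps (3 → 4 → 5 → 7 → 9 → 11 → 13 → 15 → 17; step 1 supplies the side branch and 5 is used twice).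

Steps most likely to fail:

1. Step 6. Capture of cation 10 by the ketone-bearing arene may be slow. Loss of the C3 proton would then give an isoflav-3-ene whose reprotonation erases the C3 centre of unit 1, and attack by the neighbouring 2'-benzyloxy oxygen could also compete. The fallback sets out from 9 and uses the far more nucleophilic free phenol 1 as the arene (BF3·OEt2 10 mol %, CH2Cl2, −78 °C). Attack para to the hydroxyl should give 2-bromo-4-[(3R,4S)-7-(benzyloxy)-3-[2-(benzyloxy)-4-methoxyphenyl]chroman-4-yl]-5-methoxyphenol F1. O-Benzylation (BnBr, K2CO3, DMF) gives the aryl bromide (3R,4S)-7-(benzyloxy)-4-[4-(benzyloxy)-5-bromo-2-methoxyphenyl]-3-[2-(benzyloxy)-4-methoxyphenyl]chromane F2. Palladium-catalysed α-arylation of ketone 4 with F2 under the conditions of step 3 then builds the deoxybenzoin after the arylation and comes back to the route at 11.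

2. Step 7. The addition–elimination may be sluggish because the aroyl group is tied up in the delocalised 1,3-dicarbonyl anion, and prolonged heating could lead to deformylation. The fallback sets out from 11 and uses the C1 unit at the alcohol oxidation level: aldol reaction with paraformaldehyde (K2CO3, DMSO, 60 °C) should give the hydroxymethyl ketone 1-[4-(benzyloxy)-2-fluorophenyl]-2-{2-(benzyloxy)-5-[(3R,4S)-7-(benzyloxy)-3-[2-(benzyloxy)-4-methoxyphenyl]chroman-4-yl]-4-methoxyphenyl}-3-hydroxypropan-1-one F3. Its alkoxide displaces the fluoride ortho to a free ketone and closes the ring as isoflavanone 14, now isolated. Compound 14 enters the ketone-reduction half of step 8 (same catalyst) and comes back to the route at 15.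

3. Step 8. Conjugate reduction of the bulky, poorly soluble isoflavone by the ruthenium hydride may be incomplete, or carbonyl reduction may outrun C3 epimerisation and erode the selectivity. The fallback sets out from 13 and takes the conjugate reduction out of the catalytic cascade: L-Selectride (LiBH(s-Bu)3, THF, −78 °C) should give isoflavanone 14 by 1,4-reduction. Isolated 14 is then reduced alone under dynamic kinetic resolution with RuCl[(R,R)-TsDPEN](p-cymene) and HCO2H/Et3N, coming back to the route at 15.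

**Further compounds**

F1 | step 6 | 2-bromo-4-[(3R,4S)-7-(benzyloxy)-3-[2-(benzyloxy)-4-methoxyphenyl]chroman-4-yl]-5-methoxyphenol | COc1ccc([C@@H]2COc3cc(OCc4ccccc4)ccc3[C@H]2c2cc(Br)c(O)cc2OC)c(OCc2ccccc2)c1
F2 | step 6 | (3R,4S)-7-(benzyloxy)-4-[4-(benzyloxy)-5-bromo-2-methoxyphenyl]-3-[2-(benzyloxy)-4-methoxyphenyl]chromane | COc1ccc([C@@H]2COc3cc(OCc4ccccc4)ccc3[C@H]2c2cc(Br)c(OCc3ccccc3)cc2OC)c(OCc2ccccc2)c1
F3 | step 7 | 1-[4-(benzyloxy)-2-fluorophenyl]-2-{2-(benzyloxy)-5-[(3R,4S)-7-(benzyloxy)-3-[2-(benzyloxy)-4-methoxyphenyl]chroman-4-yl]-4-methoxyphenyl}-3-hydroxypropan-1-one (both epimers at the new centre) | COc1ccc([C@@H]2COc3cc(OCc4ccccc4)ccc3[C@H]2c2cc(C(CO)C(=O)c3ccc(OCc4ccccc4)cc3F)c(OCc3ccccc3)cc2OC)c(OCc2ccccc2)c1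
F0 | step 8 | none | none
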